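(The runs are simulated with made-up constants, and the scatter is random.)

| setting | alder | elm | cedar | west | east | south-west | north | north-east | north-west |
|---|---|---|---|---|---|---|---|---|---|
| electrophile | 0.20 M | 0.20 M | 0.10 M | 0.20 M | 0.20 M | 0.20 M | 0.20 M | 0.20 M | 0.20 M |
| free base | 0.080 M | 0.32 M | 0.16 M | 0.160 M | 0.160 M | 0.160 M | 0.160 M | 0.160 M | 0.160 M |
| gas | 15 mM (held) | 15 mM (held) | 15 mM (held) | 15 mM (held) | 15 mM (held) | 15 mM (held) | 15 mM (held) | 15 mM (held) | 15 mM (held) |
| temperature | −25 °C | 8 °C | −25 °C | 0 °C | −20 °C | 10 °C | 20 °C | −5 °C | −40 °C |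
| remark | run made earlier | run made earlier | run made earlier |  |  |  |  |  |  |
| time |  |  |  | 2.0 h | 2.0 h | 2.0 h | 2.0 h | 2.0 h | 2.0 h |

| run | time / min | product / % | electrophile / % |
|---|---|---|---|
| alder | 15.0 | 2.6 | 96.4 |
| alder | 30.0 | 8.7 | 91.9 |
| alder | 50.0 | 13.2 | 86.3 |
| alder | 60.0 | 16.8 | 84.5 |
| alder | 80.0 | 22.7 | 77.1 |
| alder | 90.0 | 25.5 | 75.0 |
| elm | 4.00 | 3.1 | 96.9 |
| elm | 8.00 | 7.2 | 92.6 |
| elm | 12.0 | 11.9 | 89.5 |
| elm | 15.0 | 14.3 | 85.9 |
| elm | 20.0 | 19.2 | 81.6 |
| elm | 25.0 | 23.5 | 76.5 |
| cedar | 20.0 | 6.2 | 93.2 |
| cedar | 40.0 | 14.2 | 85.4 |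
| cedar | 60.0 | 21.4 | 78.0 |
| cedar | 80.0 | 28.1 | 71.9 |
| cedar | 90.0 | 31.4 | 68.4 |

(each reading ± 0.5 percentage points)

- what was read earlier has a scatter of 0.5 percentage points, one standard deviation
- at the start none of the gas is in solution

1. the flasks by amount of product, in percent of the electrophile charged, highest first, at 2.0 h (west / east / south-west / north / north-east / north-west)
2. the amount of product, in percent of the electrophile charged of the flask you put first, at 2.0 h
3. the amount of product, in percent of the electrophile charged of the flask you put last, at 2.0 h

- Count turnovers, taking the gas as consumed into product and calling one turnover the product equal to the gas a full solution holds, c_s = 15 mM; the last alder reading already stands at 3.40 of them, so there the dissolved gas has been renewed.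
- Two times are held against each other in a flask. The first comes from the charge and the asked time: with c_A the electrophile charged, the limiting reagent while the gas is held, and t the asked time, a = t·c_s/c_A = 9.00 min is the allowance, the time a flask may spend per turnover if it is to finish.
- The second is the turnover time τ, the elapsed time per turnover, which reads 26.5 min in alder and 7.98 min in elm. On a straight course, a/τ is the share of electrophile turned into product.
- Alder and elm differ in free base as well as temperature, and cedar changes free base together with electrophile, so the readings leave its effect unseparated; this reckoning lays the whole change on temperature.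
- Drawing ln τ straight through those two readings gives 45.7 min for north-west and 5.16 min for north, a far shorter time. So the order follows temperature, north-west reaches a/τ = 19.7%, and north, at a/τ = 1.74, should approach full conversion.
- The forecast, saying “I assume rate rises steadily with temperature”, gives the same order, north > south-west > west > north-east > east > north-west, but other numbers than this reckoning: 60% and 27%.
- The flasks stand north > south-west > west > north-east > east > north-west, with 94.4% in north and 11.0% in north-west. At 2.00 h, north-west still holds 89.0% of its electrophile. Set equal to the product in north-west, its a/τ makes its turnover time 81.8 min, longer than reckoned.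

    electrophile + nucleophile → acid set free + product (k = 0.0122 M⁻¹ s⁻¹, Ea = 54.0 kJ mol⁻¹)
    nucleophile + acid set free ⇌ protonated nucleophile, settled at all times (K = 18000 M⁻¹, ΔH = −46.0 kJ mol⁻¹)
    acid set free + free base ⇌ salt of the base (K = 3780 M⁻¹, k = 0.0166 M⁻¹ s⁻¹, Ea = 60.0 kJ mol⁻¹, ΔH = −73.0 kJ mol⁻¹)
    gas ⇌ nucleophile, rate k4*(csat - [nucleophile]) (kL = 0.00261 s⁻¹)
    (constants at −20 °C)

- Read the same north-west flask at 30 min: the allowance shrinks in proportion to the time, and with the turnover time just found a/τ gives 2.75%; the computed flask gives 2.46%.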